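## Structural features

The target is a (2S)-flavanone. Ring A (C4a to C8a) is a phloroglucinol core with OMe on C5, OH on C7 and the ring C oxygen O1 on C8a; ring C carries the C4 ketone and the C2 stereocentre, which bears ring B, a 4-hydroxyphenyl group. C8, the ring A carbon between C7–OH and C8a–O1, is bonded to chain-C5 of a 1,7-bis(4-hydroxyphenyl)heptanoid arm (chain-C1 is the CH2 next to the saturated aryl end). On the arm, chain-C3 is a secondary carbinol (S) and chain-C5 is a methine (S) that is both benzylic to ring A and allylic to the E chain-C6=C7 styrene. The two chain stereocentres are 1,3-related across the chain-C4 methylene with no ring between them, and C2 is too remote to be influenced by either. Fragile points are ring C (base opens it by retro-oxa-Michael reaction and erases C2), the pair chain-C3–OH/hydroxystyrene (protic acid closes a tetrahydropyran), the doubly activated chain-C5–H and four free phenols. The real difficulty is chain-C5, a stereocentre on a carbon attached to a di-ortho-oxygenated aryl ring that must be set relative to chain-C3 in an open chain; C2 must then be set by a reagent alone. The key step exploits the run chain-C3 to chain-C7: an oxygen on chain-C3 followed by three sp2 carbons maps onto a 2-substituted 2,3-dihydro-4H-pyran-4-one, with the ring oxygen on chain-C3, ring C2 as chain-C3, the ring carbonyl as chain-C5 and ring C5=C6 as chain-C6/C7.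

## Logic of the disconnections

30 from 28. Bonds cut: the two aryl O–CH2 acetal bonds (O7, O4′) and three O–Si bonds (chain-C3 oxygen and both chain phenols). Reason: every hydroxyl is masked until the end, and the two classes of group can be removed in one flask without base or strong protic acid. Gain: 28 has no acidic or oxidisable hydroxyl. Demand: the last step must not open ring C or add the chain-C3 hydroxyl to the styrene.

28 from 26 and 27. Bond cut: C2–C1′. Reason: on the flat enone of 26 a chiral catalyst can set C2 without help from the remote chain stereocentres. Gain: ring B and the last stereocentre are removed. Demand: the conjugate addition must overcome the low electrophilicity of a 5,7-dioxygenated, 8-substituted enone and must leave the styrene alone.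

26 from 24, 24 from 23, 23 from 21, 21 from 20. Bonds cut: O1–C2 and C2–C3 (the one-carbon unit between the phenol and the acetyl group), the acetal on O1, C4–C4a and C4a–Br. Reason: in 20 ring A has a local twofold axis through C8 and C5, so C4a and C6 are equivalent and substitution can give only one product; once the acyl group is in place, the acetal next to it is singled out by chelation. Gain: ring C is removed and ring A becomes symmetric. Demand: halogen–metal exchange on 21 must outrun deprotonation at chain-C5, and the acetal cleavage on 23 must touch only the ortho group.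

20 from 17. Bonds cut: chain-C5–H and the chain-C6=C7 π bond, traced back to a chain-C7–O bond and a chain-C5=C6 π bond. Reason: the hard stereocentre is exchanged for a carbinol centre that a ketone reduction can set, and a suprafacial hydrogen shift carries the information across the allyl unit. Gain: chain-C5 becomes sp2 and one stereocentre is reached from a ketone. Demand: clean inversion at chain-C7 without ionisation, and a single alkene geometry in 17.

17 from 16, 16 from 15, 15 from 14, 14 from 11 and 12. Bonds cut: chain-C7–H (hydride), the O–Si bond on chain-C3, and chain-C7–C(aryl). Reason: the aldehyde carbon masked in 11 is the natural acceptor for the second aryl ring. Gain: the styrene aryl ring is removed and the arm is reduced to a six-membered lactol. Demand: the reduction of 16 must distinguish an aryl from an alkenyl substituent, and the chain-C3 hydroxyl of 15 must be capped before it closes onto the ketone.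

11 from 6 and 8. Bonds cut: chain-C5–C8 (ring A); the oxygen function is moved back from chain-C7 to chain-C5. Reason: the carbonyl of 6 is the only electrophilic carbon that accepts a hindered aryl anion 1,2, and the ring holds chain-C4 and chain-C7 cis. Gain: ring A is removed as a symmetric arene and the alkene geometry is no longer a variable. Demand: addition must beat enolisation of 6, and the acid used for the transposition must spare the acetals of 8.

6 from 3 and 4. Bonds cut: chain-C3–C4 and the ring O–chain-C7 bond. Reason: the five-carbon oxygenated run is exactly an aldehyde plus a four-carbon silyloxydiene. Gain: one ring, one C–C bond and the first stereocentre are removed, leaving an achiral aldehyde and a commercial diene. Demand: a chiral Lewis acid must select one face of an unbranched, enolisable aldehyde.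

3 from 2 and 2 from 1; 8 from 7. Bonds cut: the aldehyde C–H (back to the ester C–O) and O–Si; two O–CH2 acetal bonds. Gain: commercial 1, 4, 7, 12 and 27 are reached.

## Other disconnections considered

Alternative 1: The cut removes both styryl alkenes of the arm, chain-C1=C2 and chain-C6=C7, at once. In the forward sense the cis-cyclopentenol A1 is opened by double cross-metathesis with excess styrene A2 under RuCl2(H2IMes)(=CH-C6H4-O-iPr) to give dienol A3.
- In its favour: A1 stores chain-C3 and chain-C5 as a cis-1,3 pair on a five-membered ring, where relative configuration is easy to set and to prove, and both aryl ends arrive in one operation.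
- Against it here: cyclopentene has little strain, so the opening is reversible and must be driven by excess A2 while A2 also dimerises. The ring alkene of A1 sits next to the di-ortho-substituted ring A, which hinders the ruthenium carbene. Above all, A3 has two almost identical E-styryl alkenes, and only chain-C1=C2 may be saturated; that choice rests solely on the allylic hydroxyl.
- Comparison: on structure, A1 stores both chain stereocentres and 6 only one, which is a point for the alternative. On mechanism, the chosen plan makes its two alkenes at different times by irreversible steps, so no alkene-versus-alkene selection arises, which is a point for the chosen plan. Stereocontrol is equal, since each plan rests on one asymmetric catalytic step plus a relay. On step economy the alternative is the better one for the arm itself, but it needs the selective reduction and the same ring C work.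

Alternative 2: The cut is C2–C3 of ring C. In the forward sense Rh2(PTTL)4 (the enantiomer that gives the drawn C2 configuration) decomposes diazoketone A4, and the carbenoid inserts into the benzylic C–H bond of the O1 4-silyloxybenzyl ether to give A5.
- In its favour: ring C closes and C2 is set in one neutral step, with no base and therefore no retro-oxa-Michael opening. In directness of ring C formation this alternative is the better one.
- Against it here: insertion to a six-membered ring must compete with oxonium ylide formation at the same ether oxygen followed by benzyl shift, with cyclopropanation of the chain-C6=C7 styrene, and with attack on the electron-rich rings. An acceptor-only carbenoid is the least selective kind. A4 must be made late from a di-ortho-substituted aryl ketone, and the two ring A oxygens must still be told apart to place the benzyl group.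
- Comparison: both plans set C2 with a chiral rhodium catalyst, so they are equal on the source of stereocontrol. The aryl–rhodium intermediate of the chosen plan ignores the styrene whereas a carbenoid does not, so the chosen plan is ahead on chemoselectivity. Step count is about equal once the preparation of A4 is counted.

Alternative 3: The cut is C8–C8a and C6–C7 of ring A. In the forward sense cyclobutenone A6 is heated with siloxyalkyne A7; ring opening to a vinylketene, [2+2] addition, a second ring opening and 6π-electrocyclisation give the resorcinol mono-silyl ether A8.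
- In its favour: ring A arrives with OMe, free OH and OTIPS each in place and the two flanking oxygens already different. Here the alternative is better than the chosen plan, which must differentiate two identical acetals after acylation. No hindered aryl nucleophile is needed and the conditions are neutral.
- Against it here: the whole arm with both stereocentres must exist beforehand on an alkyne, so chain-C5 becomes a propargylic and allylic methine that must be set without the aryl ring and can isomerise toward an allene. Making a siloxyalkyne from an ester in such a substrate is delicate, the sequence becomes linear, and ring C still has to be built.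
- Comparison: on structure, the alternative trades the chain-C5–aryl bond for a ring synthesis. On mechanism, the pericyclic cascade is regiochemically reliable, equal to or better than directed lithiation. On stereocontrol, the chosen plan solves chain-C5 by transposition while the alternative leaves it open. On step economy the alternative has the longer linear sequence.

Key step: step 3

Remarks before the steps:
- Abbreviations in names: TIPS = triisopropylsilyl, TBS = tert-butyldimethylsilyl, MOM = methoxymethyl. Open-chain intermediates are named with the heptanoid locants (chain-C1 = CH2 beside the saturated aryl ring, chain-C7 = styryl carbon).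
- Check of the key-step partners against the target: C2 of 6 must be S, because the CIP order there (O > ring CH2 > side-chain CH2) is the same as at chain-C3 of 30. The skeletons need no correction. The aldehyde keeps the bulky TIPS ether so that the phenolic oxygen neither binds titanium nor is lost in CF3CO2H.
- Assumption: the antipodes named for the chiral catalysts of steps 3 and 15 follow the usual facial models of these catalyst families; if a model is reversed for this substrate, the mirror-image ligand is used in that step and nothing else changes.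

## Route

Step 1
Reactants: 1 methyl 3-(4-hydroxyphenyl)propanoate
Product: 2 methyl 3-[4-(TIPS-oxy)phenyl]propanoate
Conditions: TIPSCl, imidazole, DMF, rt
Reagents that add atoms: triisopropylsilyl chloride CC(C)[Si](Cl)(C(C)C)C(C)C
Why: O-Silylation of a phenol with imidazole as base and nucleophilic catalyst; the aryl TIPS ether survives CF3CO2H, organolithium and Grignard reagents and shields the oxygen from titanium in step 3.

Step 2
Reactants: 2 methyl 3-[4-(TIPS-oxy)phenyl]propanoate
Product: 3 3-[4-(TIPS-oxy)phenyl]propanal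
Conditions: iBu2AlH (1.05 equiv), CH2Cl2, −78 °C; MeOH, then aq. potassium sodium tartrate
Reagents that add atoms: none
Why: Partial reduction of an ester; the tetrahedral aluminium hemiacetal is stable at −78 °C and gives the aldehyde only on work-up, and the aldehyde is used at once and free of acid.

Step 3
Reactants: 3 3-[4-(TIPS-oxy)phenyl]propanal; 4 (E)-1-methoxy-3-(trimethylsilyloxy)buta-1,3-diene
Product: 6 (2S)-2-{2-[4-(TIPS-oxy)phenyl]ethyl}-2,3-dihydro-4H-pyran-4-one, via Mukaiyama aldol adduct 5 (not isolated)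
Conditions: (R)-BINOL (20 mol %), Ti(OiPr)4 (10 mol %), CF3CO2H (cat.), 4 Å MS, Et2O, −20 °C; then CF3CO2H, CH2Cl2, 0 °C
Reagents that add atoms: none
Why: The binaphtholate complex of tetravalent titanium binds the aldehyde oxygen anti to the alkyl chain, and the silyloxydiene adds through an open Mukaiyama aldol transition state, the trimethylsilyl group ending on the aldolate oxygen to give 5. The closest known reaction type is the Lewis acid-catalysed asymmetric hetero-Diels–Alder reaction of aldehydes with 1-alkoxy-3-silyloxybutadienes, which runs stepwise (aldol, then cyclisation) with this catalyst class. CF3CO2H then frees the chain-C3 hydroxyl, which closes the ring by 6-endo-trig oxa-conjugate addition to the β-methoxy enone, and loss of methanol gives the vinylogous ester 6. The one new stereocentre (C2 of 6, later chain-C3) is set in the aldol step by the binaphthyl ligand alone: with the (R)-ligand the diene terminus is expected to reach the Re face of the bound aldehyde, which for an R–CH2–CHO aldehyde gives S. The step needs facial selectivity on an unbranched, enolisable aldehyde and aldol addition in preference to self-condensation; the mild Lewis acidity of the catalyst, the low temperature and the absence of a second donor site in 3 (its only other oxygen lies under the TIPS group) should secure both. In all, one C–C bond (chain-C3–C4), one C–O bond (ring O–chain-C7), one ring and one stereocentre are formed.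

Step 4
Reactants: 7 5-methoxyresorcinol
Product: 8 1-methoxy-3,5-bis(MOM-oxy)benzene
Conditions: MOMCl solution (from CH2(OMe)2, AcCl, cat. ZnBr2, toluene, rt), iPr2NEt, CH2Cl2, 0 °C → rt
Reagents that add atoms: chloromethyl methyl ether COCCl (made in the flask from dimethoxymethane COCOC and acetyl chloride CC(Cl)=O)
Why: O-Alkylation of both phenols; the acetal ethers are the directing groups for the lithiation of step 5, and the haloether is generated and consumed in solution so that it is never handled neat.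

Step 5
Reactants: 8 1-methoxy-3,5-bis(MOM-oxy)benzene; 6 (2S)-2-{2-[4-(TIPS-oxy)phenyl]ethyl}-2,3-dihydro-4H-pyran-4-one
Product: 11 (6S)-4-[4-methoxy-2,6-bis(MOM-oxy)phenyl]-6-{2-[4-(TIPS-oxy)phenyl]ethyl}-5,6-dihydro-2H-pyran-2-ol (both anomers), via aryllithium 9 (not isolated), via tertiary allylic carbinol 10 (not isolated)
Conditions: 8, n-BuLi, THF, 0 °C; 6, −78 → −30 °C; then 0.5 M aq. HCl, THF, 0 °C
Reagents that add atoms: water O
Why: Directed ortho-metalation between the two MOM-oxy groups gives 9, which adds 1,2 to the vinylogous ester carbonyl of 6 (Stork–Danheiser-type sequence). Dilute acid ionises the doubly activated carbinol 10 to a 4-aryl-2,3-dihydropyrylium ion that water captures at chain-C7, moving the oxygen function from chain-C5 to chain-C7. Because chain-C4 and chain-C7 stay in the ring, the chain-C5=C6 alkene forms as one geometrical isomer and chain-C3 is untouched.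

Step 6
Reactants: 11 (6S)-4-[4-methoxy-2,6-bis(MOM-oxy)phenyl]-6-{2-[4-(TIPS-oxy)phenyl]ethyl}-5,6-dihydro-2H-pyran-2-ol; 12 (4-bromophenoxy)triisopropylsilane
Product: 14 (3S,5E)-5-[4-methoxy-2,6-bis(MOM-oxy)phenyl]-1,7-bis[4-(TIPS-oxy)phenyl]hept-5-ene-3,7-diol (both chain-C7 epimers), via arylmagnesium bromide 13 (not isolated)
Conditions: 12, Mg, THF, rt (13, 3 equiv); then 11, 0 °C → rt; aq. NH4Cl
Reagents that add atoms: none
Why: Grignard addition to a lactol: the first equivalent of 13 deprotonates 11, the magnesium lactolate opens to the enal, and a second equivalent adds 1,2 to the β,β-disubstituted enal. The new carbinol centre is uncontrolled and is erased in step 7.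

Step 7
Reactants: 14 (3S,5E)-5-[4-methoxy-2,6-bis(MOM-oxy)phenyl]-1,7-bis[4-(TIPS-oxy)phenyl]hept-5-ene-3,7-diol
Product: 15 (3S,5E)-3-hydroxy-5-[4-methoxy-2,6-bis(MOM-oxy)phenyl]-1,7-bis[4-(TIPS-oxy)phenyl]hept-5-en-7-one
Conditions: MnO2 (activated, excess), CH2Cl2, rt
Reagents that add atoms: none
Why: MnO2 oxidises only the allylic and benzylic chain-C7 carbinol and leaves the saturated chain-C3 carbinol. The enone keeps the geometry fixed in step 5, which is also the more stable one (ring A trans to the carbonyl).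

Step 8
Reactants: 15 (3S,5E)-3-hydroxy-5-[4-methoxy-2,6-bis(MOM-oxy)phenyl]-1,7-bis[4-(TIPS-oxy)phenyl]hept-5-en-7-one
Product: 16 (3S,5E)-3-(TBS-oxy)-5-[4-methoxy-2,6-bis(MOM-oxy)phenyl]-1,7-bis[4-(TIPS-oxy)phenyl]hept-5-en-7-one
Conditions: TBSCl, imidazole, DMF, rt
Reagents that add atoms: tert-butyldimethylsilyl chloride CC(C)(C)[Si](C)(C)Cl
Why: Silylation of the secondary alcohol; it removes the hydroxyl that could close a six-membered hemiketal onto the chain-C7 ketone and that would compete in the Mitsunobu reaction of step 10.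

Step 9
Reactants: 16 (3S,5E)-3-(TBS-oxy)-5-[4-methoxy-2,6-bis(MOM-oxy)phenyl]-1,7-bis[4-(TIPS-oxy)phenyl]hept-5-en-7-one
Product: 17 (3S,5E,7R)-3-(TBS-oxy)-5-[4-methoxy-2,6-bis(MOM-oxy)phenyl]-1,7-bis[4-(TIPS-oxy)phenyl]hept-5-en-7-ol
Conditions: 2-methyl-CBS-oxazaborolidine (0.3 equiv, with the enantiomer chosen for the 7R carbinol), catecholborane, toluene, −78 → −40 °C
Reagents that add atoms: none
Why: Oxazaborolidine-catalysed (CBS) 1,2-reduction of an enone. In the s-cis enone the chain-C4 methylene flanks the carbonyl oxygen on the alkenyl side, so the catalyst boron should bind the lone pair on the aryl side and the β,β-disubstituted alkenyl arm acts as the large group; the chosen catalyst enantiomer then delivers hydride to the face that gives 7R. Catecholborane at low temperature avoids hydroboration and conjugate reduction.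

Step 10
Reactants: 17 (3S,5E,7R)-3-(TBS-oxy)-5-[4-methoxy-2,6-bis(MOM-oxy)phenyl]-1,7-bis[4-(TIPS-oxy)phenyl]hept-5-en-7-ol
Product: 20 (3S,5S,6E)-3-(TBS-oxy)-5-[4-methoxy-2,6-bis(MOM-oxy)phenyl]-1,7-bis[4-(TIPS-oxy)phenyl]hept-6-ene, via inverted sulfonylhydrazide 18 (not isolated), via allylic diazene 19 (not isolated)
Conditions: 2-O2NC6H4SO2NHNH2, PPh3, DEAD, N-methylmorpholine, −30 °C; then rt
Reagents that add atoms: none
Why: Reductive 1,3-transposition of an allylic alcohol through a monoalkyl diazene: Mitsunobu displacement by the sulfonylhydrazide inverts chain-C7 (18), loss of 2-nitrobenzenesulfinic acid on warming gives 19, and a concerted retro-ene loss of N2 places hydrogen on chain-C5 on the face where nitrogen sits. Allylic 1,3-strain with the cis chain-C4 methylene keeps chain-C7–H in the alkene plane, so the 7R carbinol of defined alkene geometry should give 5S and the E chain-C6=C7 alkene. Ring A is trans to chain-C7 on the alkene, so its ortho oxygens cannot capture the activated carbinol.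

Step 11
Reactants: 20 (3S,5S,6E)-3-(TBS-oxy)-5-[4-methoxy-2,6-bis(MOM-oxy)phenyl]-1,7-bis[4-(TIPS-oxy)phenyl]hept-6-ene
Product: 21 (3S,5S,6E)-5-[3-bromo-4-methoxy-2,6-bis(MOM-oxy)phenyl]-3-(TBS-oxy)-1,7-bis[4-(TIPS-oxy)phenyl]hept-6-ene
Conditions: NBS (1.0 equiv), MeCN, −20 °C, dark
Reagents that add atoms: N-bromosuccinimide O=C1CCC(=O)N1Br
Why: Electrophilic aromatic bromination; the trialkoxy ring A is far more nucleophilic than the silyloxyphenyl rings or the styrene, and its two free positions (C4a, C6) are equivalent by the local twofold axis through C8 and C5, so one monobromide should result.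

Step 12
Reactants: 21 (3S,5S,6E)-5-[3-bromo-4-methoxy-2,6-bis(MOM-oxy)phenyl]-3-(TBS-oxy)-1,7-bis[4-(TIPS-oxy)phenyl]hept-6-ene
Product: 23 1-{3-[(3S,5S,6E)-3-(TBS-oxy)-1,7-bis[4-(TIPS-oxy)phenyl]hept-6-en-5-yl]-6-methoxy-2,4-bis(MOM-oxy)phenyl}ethan-1-one, via aryllithium 22 (not isolated)
Conditions: t-BuLi (2.1 equiv), THF, −78 °C; then MeCON(OMe)Me, −78 → −20 °C; aq. NH4Cl
Reagents that add atoms: N-methoxy-N-methylacetamide CON(C)C(C)=O
Why: Bromine–lithium exchange is faster at −78 °C than deprotonation at chain-C5 or addition to the styrene. Acylation of 22 with the N-methoxy-N-methylamide stops at the ketone because the chelated tetrahedral adduct survives until work-up.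

Step 13
Reactants: 23 1-{3-[(3S,5S,6E)-3-(TBS-oxy)-1,7-bis[4-(TIPS-oxy)phenyl]hept-6-en-5-yl]-6-methoxy-2,4-bis(MOM-oxy)phenyl}ethan-1-one
Product: 24 1-{2-hydroxy-3-[(3S,5S,6E)-3-(TBS-oxy)-1,7-bis[4-(TIPS-oxy)phenyl]hept-6-en-5-yl]-6-methoxy-4-(MOM-oxy)phenyl}ethan-1-one
Conditions: MgBr2·OEt2 (2.5 equiv), CH2Cl2/Et2O, 0 °C → rt; aq. NH4Cl
Reagents that add atoms: none
Why: Chelation-controlled cleavage of an acetal ether: magnesium held between the ketone oxygen and the ortho MOM-oxy group activates only that acetal toward bromide and gives the hydrogen-bonded 2′-phenol. The para acetal, the methyl ether and the silyl ethers cannot form this chelate.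

Step 14
Reactants: 24 1-{2-hydroxy-3-[(3S,5S,6E)-3-(TBS-oxy)-1,7-bis[4-(TIPS-oxy)phenyl]hept-6-en-5-yl]-6-methoxy-4-(MOM-oxy)phenyl}ethan-1-one
Product: 26 8-[(3S,5S,6E)-3-(TBS-oxy)-1,7-bis[4-(TIPS-oxy)phenyl]hept-6-en-5-yl]-5-methoxy-7-(MOM-oxy)-4H-chromen-4-one, via enaminone 25 (not isolated)
Conditions: Me2NCH(OMe)2, toluene, 90 °C; then AcOH, 40 °C
Reagents that add atoms: N,N-dimethylformamide dimethyl acetal COC(OC)N(C)C
Why: Condensation of the methyl ketone with the formamide acetal gives 25; mild acid closes ring C by addition of the phenol to the β-carbon and loss of dimethylamine (6-endo-trig addition–elimination), the standard chromone synthesis from 2′-hydroxyacetophenones.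

Step 15
Reactants: 26 8-[(3S,5S,6E)-3-(TBS-oxy)-1,7-bis[4-(TIPS-oxy)phenyl]hept-6-en-5-yl]-5-methoxy-7-(MOM-oxy)-4H-chromen-4-one; 27 [4-(MOM-oxy)phenyl]boronic acid
Product: 28 (2S)-8-[(3S,5S,6E)-3-(TBS-oxy)-1,7-bis[4-(TIPS-oxy)phenyl]hept-6-en-5-yl]-5-methoxy-7-(MOM-oxy)-2-[4-(MOM-oxy)phenyl]-2,3-dihydro-4H-chromen-4-one
Conditions: 27 (3 equiv), [RhCl(C2H4)2]2 (3 mol %), (1S,4S)-2,5-diphenylbicyclo[2.2.2]octa-2,5-diene (7 mol %), K3PO4 (0.5 equiv), toluene/H2O (10:1), 50 °C
Reagents that add atoms: none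
Why: Rhodium-catalysed asymmetric conjugate addition of an arylboronic acid to a chromone (Hayashi–Miyaura reaction): the aryl–rhodium species bound to the chiral diene adds across C2=C3 from one face and water protonates the oxa-π-allyl intermediate. The ligand antipode is the one that gives (S)-3-arylcyclohexanones from cyclohexenone, which corresponds to 2S here; the remote chain stereocentres take no part. The two-phase, weakly basic medium limits retro-oxa-Michael opening of the product.

Step 16
Reactants: 28 (2S)-8-[(3S,5S,6E)-3-(TBS-oxy)-1,7-bis[4-(TIPS-oxy)phenyl]hept-6-en-5-yl]-5-methoxy-7-(MOM-oxy)-2-[4-(MOM-oxy)phenyl]-2,3-dihydro-4H-chromen-4-one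
Product: 30 (2S)-7-hydroxy-8-[(3S,5S,6E)-3-hydroxy-1,7-bis(4-hydroxyphenyl)hept-6-en-5-yl]-2-(4-hydroxyphenyl)-5-methoxy-2,3-dihydro-4H-chromen-4-one, via bis(trimethylsilyl) ether 29 (not isolated)
Conditions: TMSOTf, 2,2′-bipyridyl, CH2Cl2, 0 °C → rt; then HF·pyridine, pyridine, THF, 0 °C → rt
Reagents that add atoms: none
Why: The silyl triflate–bipyridyl pair converts aryl MOM ethers into aryl silyl ethers without protic acid, and buffered fluoride then removes all five silyl groups. No base is present, so ring C should not open, and no strong acid is present, so the chain-C3 hydroxyl should not add to the hydroxystyrene.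

## Compound list

1 | methyl 3-(4-hydroxyphenyl)propanoate | COC(=O)CCc1ccc(O)cc1 | starting material
2 | methyl 3-[4-(TIPS-oxy)phenyl]propanoate | COC(=O)CCc1ccc(O[Si](C(C)C)(C(C)C)C(C)C)cc1 | intermediate
3 | 3-[4-(TIPS-oxy)phenyl]propanal | O=CCCc1ccc(O[Si](C(C)C)(C(C)C)C(C)C)cc1 | intermediate
4 | (E)-1-methoxy-3-(trimethylsilyloxy)buta-1,3-diene | CO/C=C/C(=C)O[Si](C)(C)C | starting material
5 | (1E,5S)-1-methoxy-7-[4-(TIPS-oxy)phenyl]-5-(trimethylsilyloxy)hept-1-en-3-one | CO/C=C/C(=O)C[C@@H](O[Si](C)(C)C)CCc1ccc(O[Si](C(C)C)(C(C)C)C(C)C)cc1 | intermediate (not isolated)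
6 | (2S)-2-{2-[4-(TIPS-oxy)phenyl]ethyl}-2,3-dihydro-4H-pyran-4-one | O=C1C=CO[C@@H](CCc2ccc(O[Si](C(C)C)(C(C)C)C(C)C)cc2)C1 | intermediate
7 | 5-methoxyresorcinol (5-methoxybenzene-1,3-diol) | COc1cc(O)cc(O)c1 | starting material
8 | 1-methoxy-3,5-bis(MOM-oxy)benzene | COCOc1cc(OC)cc(OCOC)c1 | intermediate
9 | [4-methoxy-2,6-bis(MOM-oxy)phenyl]lithium | [Li]c1c(OCOC)cc(OC)cc1OCOC | intermediate (not isolated)
10 | (2S)-4-[4-methoxy-2,6-bis(MOM-oxy)phenyl]-2-{2-[4-(TIPS-oxy)phenyl]ethyl}-3,4-dihydro-2H-pyran-4-ol (both C4 epimers) | OC1(c2c(OCOC)cc(OC)cc2OCOC)C=CO[C@@H](CCc2ccc(O[Si](C(C)C)(C(C)C)C(C)C)cc2)C1 | intermediate (not isolated)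
11 | (6S)-4-[4-methoxy-2,6-bis(MOM-oxy)phenyl]-6-{2-[4-(TIPS-oxy)phenyl]ethyl}-5,6-dihydro-2H-pyran-2-ol (both anomers) | OC1C=C(c2c(OCOC)cc(OC)cc2OCOC)C[C@H](CCc2ccc(O[Si](C(C)C)(C(C)C)C(C)C)cc2)O1 | intermediate
12 | (4-bromophenoxy)triisopropylsilane | Brc1ccc(O[Si](C(C)C)(C(C)C)C(C)C)cc1 | starting material
13 | [4-(TIPS-oxy)phenyl]magnesium bromide | Br[Mg]c1ccc(O[Si](C(C)C)(C(C)C)C(C)C)cc1 | intermediate (not isolated)
14 | (3S,5E)-5-[4-methoxy-2,6-bis(MOM-oxy)phenyl]-1,7-bis[4-(TIPS-oxy)phenyl]hept-5-ene-3,7-diol (both chain-C7 epimers) | OC(c1ccc(O[Si](C(C)C)(C(C)C)C(C)C)cc1)/C=C(/c1c(OCOC)cc(OC)cc1OCOC)C[C@@H](O)CCc1ccc(O[Si](C(C)C)(C(C)C)C(C)C)cc1 | intermediate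
15 | (3S,5E)-3-hydroxy-5-[4-methoxy-2,6-bis(MOM-oxy)phenyl]-1,7-bis[4-(TIPS-oxy)phenyl]hept-5-en-7-one | O=C(c1ccc(O[Si](C(C)C)(C(C)C)C(C)C)cc1)/C=C(/c1c(OCOC)cc(OC)cc1OCOC)C[C@@H](O)CCc1ccc(O[Si](C(C)C)(C(C)C)C(C)C)cc1 | intermediate
16 | (3S,5E)-3-(TBS-oxy)-5-[4-methoxy-2,6-bis(MOM-oxy)phenyl]-1,7-bis[4-(TIPS-oxy)phenyl]hept-5-en-7-one | O=C(c1ccc(O[Si](C(C)C)(C(C)C)C(C)C)cc1)/C=C(/c1c(OCOC)cc(OC)cc1OCOC)C[C@@H](O[Si](C)(C)C(C)(C)C)CCc1ccc(O[Si](C(C)C)(C(C)C)C(C)C)cc1 | intermediate
17 | (3S,5E,7R)-3-(TBS-oxy)-5-[4-methoxy-2,6-bis(MOM-oxy)phenyl]-1,7-bis[4-(TIPS-oxy)phenyl]hept-5-en-7-ol | O[C@@H](c1ccc(O[Si](C(C)C)(C(C)C)C(C)C)cc1)/C=C(/c1c(OCOC)cc(OC)cc1OCOC)C[C@@H](O[Si](C)(C)C(C)(C)C)CCc1ccc(O[Si](C(C)C)(C(C)C)C(C)C)cc1 | intermediate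
18 | N-{(3S,5E,7S)-3-(TBS-oxy)-5-[4-methoxy-2,6-bis(MOM-oxy)phenyl]-1,7-bis[4-(TIPS-oxy)phenyl]hept-5-en-7-yl}-2-nitrobenzenesulfonohydrazide | NN([C@H](c1ccc(O[Si](C(C)C)(C(C)C)C(C)C)cc1)/C=C(/c1c(OCOC)cc(OC)cc1OCOC)C[C@@H](O[Si](C)(C)C(C)(C)C)CCc1ccc(O[Si](C(C)C)(C(C)C)C(C)C)cc1)S(=O)(=O)c1ccccc1[N+](=O)[O-] | intermediate (not isolated)
19 | {(3S,5E,7S)-3-(TBS-oxy)-5-[4-methoxy-2,6-bis(MOM-oxy)phenyl]-1,7-bis[4-(TIPS-oxy)phenyl]hept-5-en-7-yl}diazene | N=N[C@H](c1ccc(O[Si](C(C)C)(C(C)C)C(C)C)cc1)/C=C(/c1c(OCOC)cc(OC)cc1OCOC)C[C@@H](O[Si](C)(C)C(C)(C)C)CCc1ccc(O[Si](C(C)C)(C(C)C)C(C)C)cc1 | intermediate (not isolated)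
20 | (3S,5S,6E)-3-(TBS-oxy)-5-[4-methoxy-2,6-bis(MOM-oxy)phenyl]-1,7-bis[4-(TIPS-oxy)phenyl]hept-6-ene | COc1cc(OCOC)c([C@H](/C=C/c2ccc(O[Si](C(C)C)(C(C)C)C(C)C)cc2)C[C@@H](O[Si](C)(C)C(C)(C)C)CCc2ccc(O[Si](C(C)C)(C(C)C)C(C)C)cc2)c(OCOC)c1 | intermediate
21 | (3S,5S,6E)-5-[3-bromo-4-methoxy-2,6-bis(MOM-oxy)phenyl]-3-(TBS-oxy)-1,7-bis[4-(TIPS-oxy)phenyl]hept-6-ene | COc1cc(OCOC)c([C@H](/C=C/c2ccc(O[Si](C(C)C)(C(C)C)C(C)C)cc2)C[C@@H](O[Si](C)(C)C(C)(C)C)CCc2ccc(O[Si](C(C)C)(C(C)C)C(C)C)cc2)c(OCOC)c1Br | intermediate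
22 | {3-[(3S,5S,6E)-3-(TBS-oxy)-1,7-bis[4-(TIPS-oxy)phenyl]hept-6-en-5-yl]-6-methoxy-2,4-bis(MOM-oxy)phenyl}lithium | COc1cc(OCOC)c([C@H](/C=C/c2ccc(O[Si](C(C)C)(C(C)C)C(C)C)cc2)C[C@@H](O[Si](C)(C)C(C)(C)C)CCc2ccc(O[Si](C(C)C)(C(C)C)C(C)C)cc2)c(OCOC)c1[Li] | intermediate (not isolated)
23 | 1-{3-[(3S,5S,6E)-3-(TBS-oxy)-1,7-bis[4-(TIPS-oxy)phenyl]hept-6-en-5-yl]-6-methoxy-2,4-bis(MOM-oxy)phenyl}ethan-1-one | COc1cc(OCOC)c([C@H](/C=C/c2ccc(O[Si](C(C)C)(C(C)C)C(C)C)cc2)C[C@@H](O[Si](C)(C)C(C)(C)C)CCc2ccc(O[Si](C(C)C)(C(C)C)C(C)C)cc2)c(OCOC)c1C(C)=O | intermediate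
24 | 1-{2-hydroxy-3-[(3S,5S,6E)-3-(TBS-oxy)-1,7-bis[4-(TIPS-oxy)phenyl]hept-6-en-5-yl]-6-methoxy-4-(MOM-oxy)phenyl}ethan-1-one | COc1cc(OCOC)c([C@H](/C=C/c2ccc(O[Si](C(C)C)(C(C)C)C(C)C)cc2)C[C@@H](O[Si](C)(C)C(C)(C)C)CCc2ccc(O[Si](C(C)C)(C(C)C)C(C)C)cc2)c(O)c1C(C)=O | intermediate
25 | (2E)-3-(dimethylamino)-1-{2-hydroxy-3-[(3S,5S,6E)-3-(TBS-oxy)-1,7-bis[4-(TIPS-oxy)phenyl]hept-6-en-5-yl]-6-methoxy-4-(MOM-oxy)phenyl}prop-2-en-1-one | COc1cc(OCOC)c([C@H](/C=C/c2ccc(O[Si](C(C)C)(C(C)C)C(C)C)cc2)C[C@@H](O[Si](C)(C)C(C)(C)C)CCc2ccc(O[Si](C(C)C)(C(C)C)C(C)C)cc2)c(O)c1C(=O)/C=C/N(C)C | intermediate (not isolated)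
26 | 8-[(3S,5S,6E)-3-(TBS-oxy)-1,7-bis[4-(TIPS-oxy)phenyl]hept-6-en-5-yl]-5-methoxy-7-(MOM-oxy)-4H-chromen-4-one | COc1cc(OCOC)c([C@H](/C=C/c2ccc(O[Si](C(C)C)(C(C)C)C(C)C)cc2)C[C@@H](O[Si](C)(C)C(C)(C)C)CCc2ccc(O[Si](C(C)C)(C(C)C)C(C)C)cc2)c2c1C(=O)C=CO2 | intermediate
27 | [4-(MOM-oxy)phenyl]boronic acid | OB(O)c1ccc(OCOC)cc1 | starting material
28 | (2S)-8-[(3S,5S,6E)-3-(TBS-oxy)-1,7-bis[4-(TIPS-oxy)phenyl]hept-6-en-5-yl]-5-methoxy-7-(MOM-oxy)-2-[4-(MOM-oxy)phenyl]-2,3-dihydro-4H-chromen-4-one | COc1cc(OCOC)c([C@H](/C=C/c2ccc(O[Si](C(C)C)(C(C)C)C(C)C)cc2)C[C@@H](O[Si](C)(C)C(C)(C)C)CCc2ccc(O[Si](C(C)C)(C(C)C)C(C)C)cc2)c2c1C(=O)C[C@@H](c1ccc(OCOC)cc1)O2 | intermediate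
29 | (2S)-8-[(3S,5S,6E)-3-(TBS-oxy)-1,7-bis[4-(TIPS-oxy)phenyl]hept-6-en-5-yl]-5-methoxy-7-(trimethylsilyloxy)-2-[4-(trimethylsilyloxy)phenyl]-2,3-dihydro-4H-chromen-4-one | COc1cc(O[Si](C)(C)C)c([C@H](/C=C/c2ccc(O[Si](C(C)C)(C(C)C)C(C)C)cc2)C[C@@H](O[Si](C)(C)C(C)(C)C)CCc2ccc(O[Si](C(C)C)(C(C)C)C(C)C)cc2)c2c1C(=O)C[C@@H](c1ccc(O[Si](C)(C)C)cc1)O2 | intermediate (not isolated)
30 | (2S)-7-hydroxy-8-[(3S,5S,6E)-3-hydroxy-1,7-bis(4-hydroxyphenyl)hept-6-en-5-yl]-2-(4-hydroxyphenyl)-5-methoxy-2,3-dihydro-4H-chromen-4-one | COc1cc(O)c([C@H](/C=C/c2ccc(O)cc2)C[C@@H](O)CCc2ccc(O)cc2)c2c1C(=O)C[C@@H](c1ccc(O)cc1)O2 | target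

## Step count and least certain steps

Total: 16 steps. Longest linear sequence: 15 steps (steps 1 to 3 and 5 to 16, from 1); step 4 is a one-step side branch. Compounds 12 and 27 are taken as commercial.

Step 3 (key step). What may go wrong: incomplete facial discrimination on the linear aldehyde, and self-condensation of the enolisable aldehyde or oligomerisation of the diene before the aldol step. Fallback, setting out from 3 and returning at 6: asymmetric allylboration of 3 with the B-allyldiisopinocampheylborane antipode that attacks the Re face should give (3S)-1-[4-(TIPS-oxy)phenyl]hex-5-en-3-ol F1. Wacker oxidation (PdCl2, CuCl, O2, DMF/H2O) converts the terminal alkene into the methyl ketone (4S)-4-hydroxy-6-[4-(TIPS-oxy)phenyl]hexan-2-one F2. Condensation with Me2NCH(OMe)2 gives the enaminone (1E,5S)-1-(dimethylamino)-5-hydroxy-7-[4-(TIPS-oxy)phenyl]hept-1-en-3-one F3, and mild acid closes it to 6 with loss of dimethylamine.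

Step 5. What may go wrong: enolisation of 6 by the hindered aryllithium instead of addition (transmetalation to cerium with CeCl3 would be the first remedy), partial lithiation of 8 next to the methoxy group, and, in the acid stage, loss of a proton from the dihydropyrylium ion followed by electrocyclic opening of the resulting 2H-pyran. Fallback for the transposition, setting out from 10 (isolated after a NaHCO3 quench) and returning at 11: oxidative allylic transposition of the tertiary carbinol (Babler–Dauben oxidation) with pyridinium chlorochromate (C5H5NH)[CrO3Cl] buffered with NaOAc should give the lactone (6S)-4-[4-methoxy-2,6-bis(MOM-oxy)phenyl]-6-{2-[4-(TIPS-oxy)phenyl]ethyl}-5,6-dihydro-2H-pyran-2-one F4, which iBu2AlH at −78 °C reduces to 11.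

Step 9. What may go wrong: the two sp2 substituents of the ketone are of similar size, so facial selectivity may be low, and the catalyst enantiomer that gives 17 is chosen by trial rather than from the model. Fallback, setting out from 16 and returning at 20 (it also replaces step 10): catalytic asymmetric conjugate reduction (Cu(OAc)2, the DTBM-SEGPHOS antipode that places hydride on the required face of chain-C5, polymethylhydrosiloxane, t-BuOH, toluene) should give the saturated ketone (3S)-3-(TBS-oxy)-5-[4-methoxy-2,6-bis(MOM-oxy)phenyl]-1,7-bis[4-(TIPS-oxy)phenyl]heptan-7-one with chain-C5 as in 20, F5. NaBH4 gives the carbinol mixture (3S)-3-(TBS-oxy)-5-[4-methoxy-2,6-bis(MOM-oxy)phenyl]-1,7-bis[4-(TIPS-oxy)phenyl]heptan-7-ol F6, and syn-dehydration with methyl N-(triethylammoniosulfonyl)carbamate gives the E-styrene 20.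

Step 10. What may go wrong: ionisation of the activated chain-C7 oxyphosphonium (a doubly stabilised allyl/benzyl cation), which would erode the inversion, allow attack at chain-C5 or allow capture by the chain-C3 silyl ether oxygen. Fallback, setting out from 17 and returning at 20: acylation with methyl chloroformate and pyridine gives the carbonate methyl (3S,5E,7R)-3-(TBS-oxy)-5-[4-methoxy-2,6-bis(MOM-oxy)phenyl]-1,7-bis[4-(TIPS-oxy)phenyl]hept-5-en-7-yl carbonate F7. Formate reduction with Pd(OAc)2, n-Bu3P and HCO2NH4 goes through a π-allyl complex of divalent palladium formed with inversion, and hydride passes from palladium to the more substituted terminus (chain-C5) on the metal face, so the hydrogen again arrives anti to the original C–O bond and the same 5S, 6E product is expected.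

Step 13. What may go wrong: cleavage of both MOM ethers or none, if the chelate does not discriminate enough. Fallback, setting out from 23 and returning at 24: both aryl acetals are removed with TMSOTf and 2,2′-bipyridyl followed by water, which leaves the alkyl TBS ether, to give 1-{2,4-dihydroxy-3-[(3S,5S,6E)-3-(TBS-oxy)-1,7-bis[4-(TIPS-oxy)phenyl]hept-6-en-5-yl]-6-methoxyphenyl}ethan-1-one F8. One equivalent of MOMCl with iPr2NEt then protects the free 4-hydroxyl and leaves the hydrogen-bonded 2-hydroxyl, giving 24.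

Step 15. What may go wrong: slow addition to an electron-rich, 8-substituted chromone, protodeboronation of the electron-rich boronic acid, and base-induced ring opening of the product with loss of C2 configuration. Fallback, setting out from 24 and returning at 28: pyrrolidine-mediated aldol condensation with 4-(methoxymethoxy)benzaldehyde gives the chalcone (2E)-1-{2-hydroxy-3-[(3S,5S,6E)-3-(TBS-oxy)-1,7-bis[4-(TIPS-oxy)phenyl]hept-6-en-5-yl]-6-methoxy-4-(MOM-oxy)phenyl}-3-[4-(MOM-oxy)phenyl]prop-2-en-1-one F9. It cyclises under the same conditions (oxa-Michael addition) to 28 together with its C2 epimer, the (2R)-flavanone F10. The two are diastereomers and would be separated by preparative chromatography, and F10 would be re-equilibrated through F9 and recycled. This fallback gives up catalyst control at C2.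

Further compounds

F1 | step 3 | (3S)-1-[4-(TIPS-oxy)phenyl]hex-5-en-3-ol | C=CC[C@@H](O)CCc1ccc(O[Si](C(C)C)(C(C)C)C(C)C)cc1
F2 | step 3 | (4S)-4-hydroxy-6-[4-(TIPS-oxy)phenyl]hexan-2-one | CC(=O)C[C@@H](O)CCc1ccc(O[Si](C(C)C)(C(C)C)C(C)C)cc1
F3 | step 3 | (1E,5S)-1-(dimethylamino)-5-hydroxy-7-[4-(TIPS-oxy)phenyl]hept-1-en-3-one | CN(C)/C=C/C(=O)C[C@@H](O)CCc1ccc(O[Si](C(C)C)(C(C)C)C(C)C)cc1
F4 | step 5 | (6S)-4-[4-methoxy-2,6-bis(MOM-oxy)phenyl]-6-{2-[4-(TIPS-oxy)phenyl]ethyl}-5,6-dihydro-2H-pyran-2-one | O=C1C=C(c2c(OCOC)cc(OC)cc2OCOC)C[C@H](CCc2ccc(O[Si](C(C)C)(C(C)C)C(C)C)cc2)O1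
F5 | step 9 | (3S)-3-(TBS-oxy)-5-[4-methoxy-2,6-bis(MOM-oxy)phenyl]-1,7-bis[4-(TIPS-oxy)phenyl]heptan-7-one, chain-C5 as in 20 | O=C(c1ccc(O[Si](C(C)C)(C(C)C)C(C)C)cc1)C[C@@H](c1c(OCOC)cc(OC)cc1OCOC)C[C@@H](O[Si](C)(C)C(C)(C)C)CCc1ccc(O[Si](C(C)C)(C(C)C)C(C)C)cc1
F6 | step 9 | (3S)-3-(TBS-oxy)-5-[4-methoxy-2,6-bis(MOM-oxy)phenyl]-1,7-bis[4-(TIPS-oxy)phenyl]heptan-7-ol, chain-C5 as in 20, both chain-C7 epimers | OC(c1ccc(O[Si](C(C)C)(C(C)C)C(C)C)cc1)C[C@@H](c1c(OCOC)cc(OC)cc1OCOC)C[C@@H](O[Si](C)(C)C(C)(C)C)CCc1ccc(O[Si](C(C)C)(C(C)C)C(C)C)cc1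
F7 | step 10 | methyl (3S,5E,7R)-3-(TBS-oxy)-5-[4-methoxy-2,6-bis(MOM-oxy)phenyl]-1,7-bis[4-(TIPS-oxy)phenyl]hept-5-en-7-yl carbonate | COC(=O)O[C@@H](c1ccc(O[Si](C(C)C)(C(C)C)C(C)C)cc1)/C=C(/c1c(OCOC)cc(OC)cc1OCOC)C[C@@H](O[Si](C)(C)C(C)(C)C)CCc1ccc(O[Si](C(C)C)(C(C)C)C(C)C)cc1
F8 | step 13 | 1-{2,4-dihydroxy-3-[(3S,5S,6E)-3-(TBS-oxy)-1,7-bis[4-(TIPS-oxy)phenyl]hept-6-en-5-yl]-6-methoxyphenyl}ethan-1-one | COc1cc(O)c([C@H](/C=C/c2ccc(O[Si](C(C)C)(C(C)C)C(C)C)cc2)C[C@@H](O[Si](C)(C)C(C)(C)C)CCc2ccc(O[Si](C(C)C)(C(C)C)C(C)C)cc2)c(O)c1C(C)=O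
F9 | step 15 | (2E)-1-{2-hydroxy-3-[(3S,5S,6E)-3-(TBS-oxy)-1,7-bis[4-(TIPS-oxy)phenyl]hept-6-en-5-yl]-6-methoxy-4-(MOM-oxy)phenyl}-3-[4-(MOM-oxy)phenyl]prop-2-en-1-one | COc1cc(OCOC)c([C@H](/C=C/c2ccc(O[Si](C(C)C)(C(C)C)C(C)C)cc2)C[C@@H](O[Si](C)(C)C(C)(C)C)CCc2ccc(O[Si](C(C)C)(C(C)C)C(C)C)cc2)c(O)c1C(=O)/C=C/c1ccc(OCOC)cc1
F10 | step 15 | (2R)-8-[(3S,5S,6E)-3-(TBS-oxy)-1,7-bis[4-(TIPS-oxy)phenyl]hept-6-en-5-yl]-5-methoxy-7-(MOM-oxy)-2-[4-(MOM-oxy)phenyl]-2,3-dihydro-4H-chromen-4-one | COc1cc(OCOC)c([C@H](/C=C/c2ccc(O[Si](C(C)C)(C(C)C)C(C)C)cc2)C[C@@H](O[Si](C)(C)C(C)(C)C)CCc2ccc(O[Si](C(C)C)(C(C)C)C(C)C)cc2)c2c1C(=O)C[C@H](c1ccc(OCOC)cc1)O2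
A1 | alternative 1 | (1R,4S)-4-[4-methoxy-2,6-bis(MOM-oxy)phenyl]cyclopent-2-en-1-ol (cis) | O[C@H]1C=C[C@@H](c2c(OCOC)cc(OC)cc2OCOC)C1
A2 | alternative 1 | 1-ethenyl-4-(MOM-oxy)benzene | C=Cc1ccc(OCOC)cc1
A3 | alternative 1 | (1E,3R,5S,6E)-5-[4-methoxy-2,6-bis(MOM-oxy)phenyl]-1,7-bis[4-(MOM-oxy)phenyl]hepta-1,6-dien-3-ol | COc1cc(OCOC)c([C@H](/C=C/c2ccc(OCOC)cc2)C[C@@H](O)/C=C/c2ccc(OCOC)cc2)c(OCOC)c1
A4 | alternative 2 | 2-diazo-1-{2-[4-(TBS-oxy)benzyloxy]-4-(TBS-oxy)-3-[(3S,5S,6E)-3-(TBS-oxy)-1,7-bis[4-(TBS-oxy)phenyl]hept-6-en-5-yl]-6-methoxyphenyl}ethan-1-one | COc1cc(O[Si](C)(C)C(C)(C)C)c([C@H](/C=C/c2ccc(O[Si](C)(C)C(C)(C)C)cc2)C[C@@H](O[Si](C)(C)C(C)(C)C)CCc2ccc(O[Si](C)(C)C(C)(C)C)cc2)c(OCc2ccc(O[Si](C)(C)C(C)(C)C)cc2)c1C(=O)C=[N+]=[N-]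
A5 | alternative 2 | penta-TBS ether of 30 | COc1cc(O[Si](C)(C)C(C)(C)C)c([C@H](/C=C/c2ccc(O[Si](C)(C)C(C)(C)C)cc2)C[C@@H](O[Si](C)(C)C(C)(C)C)CCc2ccc(O[Si](C)(C)C(C)(C)C)cc2)c2c1C(=O)C[C@@H](c1ccc(O[Si](C)(C)C(C)(C)C)cc1)O2
A6 | alternative 3 | 3-methoxycyclobut-2-en-1-one | COC1=CC(=O)C1
A7 | alternative 3 | {[(3S,5S)-5-(TBS-oxy)-7-[4-(MOM-oxy)phenyl]-3-{(E)-2-[4-(MOM-oxy)phenyl]ethenyl}hept-1-yn-1-yl]oxy}triisopropylsilane | CC(C)[Si](OC#C[C@H](/C=C/c1ccc(OCOC)cc1)C[C@@H](O[Si](C)(C)C(C)(C)C)CCc1ccc(OCOC)cc1)(C(C)C)C(C)C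
A8 | alternative 3 | 2-[(3S,5S,6E)-3-(TBS-oxy)-1,7-bis[4-(MOM-oxy)phenyl]hept-6-en-5-yl]-5-methoxy-3-(TIPS-oxy)phenol | COc1cc(O)c([C@H](/C=C/c2ccc(OCOC)cc2)C[C@@H](O[Si](C)(C)C(C)(C)C)CCc2ccc(OCOC)cc2)c(O[Si](C(C)C)(C(C)C)C(C)C)c1
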